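The flavone is cut at its C4 carbonyl, which sits between C4a of ring A and the C3=C2 unit bearing ring B, and at the O1–C2 bond of pyranone ring C. One palladium-mediated operation joins an ortho-iodophenol (ring A with O1 and the future C4a), carbon monoxide (C4) and an arylacetylene (C3, C2 and ring B), then closes ring C. The precursor is 2-iodo-3,5,6-trimethoxyphenol, whose iodine is placed by MOM-directed lithiation so that its position is not left to electrophilic substitution. The alkyne carries the catechol as benzyl ethers. The 3-methoxyl is added afterwards, and one boron trichloride treatment unmasks the three phenols.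

Key step: step 8

Remark: the target has no stereocentre and is achiral, so there is nothing to control or resolve; the racemic compounds that appear in two fallbacks lose their stereocentres again.

Step 1
Reactants: 1 2-hydroxy-4,6-dimethoxybenzaldehyde
Product: 2 2,4-dimethoxy-6-(methoxymethoxy)benzaldehyde
Conditions: NaH, MOMCl, DMF, 0 °C → rt
Reagents that add atoms: chloromethyl methyl ether, COCCl
Why: Williamson-type O-alkylation of the sodium phenoxide, with sodium hydride chosen because the hydroxyl is hydrogen-bonded to the aldehyde and reacts sluggishly with amine bases.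

Step 2
Reactants: 2 2,4-dimethoxy-6-(methoxymethoxy)benzaldehyde
Product: 4 2,4-dimethoxy-6-(methoxymethoxy)phenol, via aryl formate 3 (not isolated)
Conditions: mCPBA, CH2Cl2, 0 °C → rt; Na2S2O3/NaHCO3 wash; then K2CO3 (cat.), MeOH, rt
Reagents that add atoms: meta-chloroperoxybenzoic acid, O=C(OO)c1cccc(Cl)c1
Why: Baeyer–Villiger (Dakin-type) oxidation in which the electron-rich trioxygenated aryl group migrates in preference to hydride, followed by mild methanolysis of formate 3 that leaves the MOM acetal intact.

Step 3
Reactants: 4 2,4-dimethoxy-6-(methoxymethoxy)phenol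
Product: 5 1,2,5-trimethoxy-3-(methoxymethoxy)benzene
Conditions: MeI, K2CO3, acetone, reflux
Reagents that add atoms: iodomethane, CI
Why: Williamson O-methylation of the only free phenol fixes the future 8-methoxyl while the MOM group keeps the neighbouring oxygen, the future O1, distinct.

Step 4
Reactants: 5 1,2,5-trimethoxy-3-(methoxymethoxy)benzene
Product: 7 2-iodo-1,4,5-trimethoxy-3-(methoxymethoxy)benzene, via aryllithium 6 (not isolated)
Conditions: n-BuLi, THF, 0 °C; then I2, −78 °C → rt
Reagents that add atoms: iodine, II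
Why: Directed ortho-metalation, in which the MOM ether (the stronger director, turned toward C4–H by its methoxy neighbour) and the 5-methoxyl together activate the C–H between them over the C–H flanked by two methoxyls, and iodine quenches aryllithium 6.

Step 5
Reactants: 7 2-iodo-1,4,5-trimethoxy-3-(methoxymethoxy)benzene
Product: 8 2-iodo-3,5,6-trimethoxyphenol
Conditions: conc. HCl (cat.), MeOH, 40 °C
Reagents that add atoms: none
Why: Acid-catalysed acetal exchange with methanol removes the MOM group, and the methyl ethers and the aryl iodide are stable to dilute acid in the absence of a reductant.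

Step 6
Reactants: 9 2,3-dihydroxybenzaldehyde
Product: 10 2,3-bis(benzyloxy)benzaldehyde
Conditions: BnBr, K2CO3, DMF, 60 °C
Reagents that add atoms: benzyl bromide, BrCc1ccccc1
Why: Double Williamson benzylation, with warming in DMF to alkylate the chelated 2-hydroxyl as well, leaves the aldehyde untouched.

Step 7
Reactants: 10 2,3-bis(benzyloxy)benzaldehyde
Product: 12 1,2-bis(benzyloxy)-3-ethynylbenzene, via diazoalkene 11 (not isolated)
Conditions: dimethyl (1-diazo-2-oxopropyl)phosphonate, K2CO3, MeOH, rt
Reagents that add atoms: dimethyl (1-diazo-2-oxopropyl)phosphonate, COP(=O)(OC)C(=[N+]=[N-])C(C)=O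
Why: Ohira–Bestmann (Seyferth–Gilbert) homologation, in which the diazomethylphosphonate anion formed by methanolysis adds to the non-enolisable aldehyde in a Horner–Wadsworth–Emmons manner to give diazoalkene 11, which loses nitrogen and rearranges by 1,2-hydride shift to the terminal alkyne.

Step 8
Reactants: 8 2-iodo-3,5,6-trimethoxyphenol; 12 1,2-bis(benzyloxy)-3-ethynylbenzene; 13 carbon monoxide
Product: 16 2-[2,3-bis(benzyloxy)phenyl]-5,7,8-trimethoxy-4H-chromen-4-one, via hydroxyaryl ynone 14 (not isolated), via enaminone 15 (not isolated)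
Conditions: PdCl2(dppf) (5 mol %), CO (10 bar), Et2NH, 90 °C, copper-free
Reagents that add atoms: none
Why: Oxidative addition of Pd(0) into the C–I bond of 8, CO insertion to the aroyl–palladium iodide, amine-assisted acetylide transfer from 12 and reductive elimination give ynone 14 (C4a–C4 and C4–C3), after which diethylamine adds to the ynone β-carbon to give enaminone 15 and the phenol displaces the amine there to form O1–C2. The closest known reaction type is the carbonylative Sonogashira coupling of ortho-iodophenols with terminal arylacetylenes in a secondary amine, which gives flavones directly. Ring C is the only ring closed, in a 6-endo mode (6-endo-dig if the phenol attacks 14 itself, 6-endo-trig addition–elimination on 15). No stereocentre is created. Carbonylative rather than direct coupling is needed and is secured by CO pressure, the absence of copper and the ready CO insertion into the electron-rich, doubly ortho-substituted aryl–palladium species; six- rather than five-membered closure is needed and is secured by the amine relay, which makes the β-carbon the electrophilic site. The iodine of 8 fixes C4a and its ortho-hydroxyl fixes O1, so no A-ring regiochemistry is open.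

Step 9
Reactants: 16 2-[2,3-bis(benzyloxy)phenyl]-5,7,8-trimethoxy-4H-chromen-4-one
Product: 19 2-[2,3-bis(benzyloxy)phenyl]-3-hydroxy-5,7,8-trimethoxy-4H-chromen-4-one, via 3-lithioflavone 17 (not isolated), via 3-boronate 18 (not isolated)
Conditions: LDA, THF, −78 °C; B(OMe)3, −78 °C → rt; then H2O2, AcOH, rt
Reagents that add atoms: hydrogen peroxide, OO
Why: Lithiation–borylation–oxidation, a known way to convert 5,7-dialkoxyflavones into flavonols: LDA removes the C3–H (the only vinylic hydrogen next to the carbonyl, with lithium held by the C4 oxygen), trimethyl borate traps 17, and peroxide triggers the boron-to-oxygen shift in 18, all of which benzyl and methyl ethers tolerate.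

Step 10
Reactants: 19 2-[2,3-bis(benzyloxy)phenyl]-3-hydroxy-5,7,8-trimethoxy-4H-chromen-4-one
Product: 20 2-[2,3-bis(benzyloxy)phenyl]-3,5,7,8-tetramethoxy-4H-chromen-4-one
Conditions: MeI, K2CO3, DMF, rt
Reagents that add atoms: iodomethane, CI
Why: Williamson O-methylation of the only free hydroxyl, which is acidified by the adjacent carbonyl and alkylates cleanly with carbonate base.

Step 11
Reactants: 20 2-[2,3-bis(benzyloxy)phenyl]-3,5,7,8-tetramethoxy-4H-chromen-4-one
Product: 22 2-(2,3-dihydroxyphenyl)-5-hydroxy-3,7,8-trimethoxy-4H-chromen-4-one, via boron chelate 21 (not isolated)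
Conditions: BCl3, C6HMe5, CH2Cl2, −78 → 0 °C; then MeOH, aq. HCl
Reagents that add atoms: none
Why: Lewis-acid ether cleavage, in which boron trichloride removes the aryl benzyl ethers at low temperature with pentamethylbenzene trapping the benzyl cations and, on warming, cleaves only the 5-methyl ether because boron sits in a six-membered chelate between O5 and the C4 carbonyl, before aqueous methanol hydrolyses the B–O bonds of 21 to the target 22.

Compound list
1 | 2-hydroxy-4,6-dimethoxybenzaldehyde | O=Cc1c(O)cc(OC)cc1OC | starting material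
2 | 2,4-dimethoxy-6-(methoxymethoxy)benzaldehyde | O=Cc1c(OCOC)cc(OC)cc1OC | intermediate
3 | 2,4-dimethoxy-6-(methoxymethoxy)phenyl formate (not isolated) | O=COc1c(OCOC)cc(OC)cc1OC | intermediate
4 | 2,4-dimethoxy-6-(methoxymethoxy)phenol | Oc1c(OCOC)cc(OC)cc1OC | intermediate
5 | 1,2,5-trimethoxy-3-(methoxymethoxy)benzene | COc1c(OCOC)cc(OC)cc1OC | intermediate
6 | [3,4,6-trimethoxy-2-(methoxymethoxy)phenyl]lithium (not isolated) | COc1c(OCOC)c([Li])c(OC)cc1OC | intermediate
7 | 2-iodo-1,4,5-trimethoxy-3-(methoxymethoxy)benzene | COc1c(OCOC)c(I)c(OC)cc1OC | intermediate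
8 | 2-iodo-3,5,6-trimethoxyphenol | COc1cc(OC)c(I)c(O)c1OC | intermediate
9 | 2,3-dihydroxybenzaldehyde | O=Cc1cccc(O)c1O | starting material
10 | 2,3-bis(benzyloxy)benzaldehyde | O=Cc1cccc(OCc2ccccc2)c1OCc1ccccc1 | intermediate
11 | 1,2-bis(benzyloxy)-3-(2-diazoethenyl)benzene (not isolated) | [N-]=[N+]=C=Cc1cccc(OCc2ccccc2)c1OCc1ccccc1 | intermediate
12 | 1,2-bis(benzyloxy)-3-ethynylbenzene | C#Cc1cccc(OCc2ccccc2)c1OCc1ccccc1 | intermediate
13 | carbon monoxide | [C-]#[O+] | starting material
14 | 3-[2,3-bis(benzyloxy)phenyl]-1-(2-hydroxy-3,4,6-trimethoxyphenyl)prop-2-yn-1-one (not isolated) | COc1cc(OC)c(C(=O)C#Cc2cccc(OCc3ccccc3)c2OCc2ccccc2)c(O)c1OC | intermediate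
15 | 3-[2,3-bis(benzyloxy)phenyl]-3-(diethylamino)-1-(2-hydroxy-3,4,6-trimethoxyphenyl)prop-2-en-1-one (not isolated, double-bond geometry not defined) | CCN(CC)C(=CC(=O)c1c(O)c(OC)c(OC)cc1OC)c1cccc(OCc2ccccc2)c1OCc1ccccc1 | intermediate
16 | 2-[2,3-bis(benzyloxy)phenyl]-5,7,8-trimethoxy-4H-chromen-4-one | COc1cc(OC)c2c(=O)cc(-c3cccc(OCc4ccccc4)c3OCc3ccccc3)oc2c1OC | intermediate
17 | 3-lithio derivative of 16 (not isolated) | COc1cc(OC)c2c(=O)c([Li])c(-c3cccc(OCc4ccccc4)c3OCc3ccccc3)oc2c1OC | intermediate
18 | dimethyl {2-[2,3-bis(benzyloxy)phenyl]-5,7,8-trimethoxy-4-oxo-4H-chromen-3-yl}boronate (not isolated) | COc1cc(OC)c2c(=O)c(B(OC)OC)c(-c3cccc(OCc4ccccc4)c3OCc3ccccc3)oc2c1OC | intermediate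
19 | 2-[2,3-bis(benzyloxy)phenyl]-3-hydroxy-5,7,8-trimethoxy-4H-chromen-4-one | COc1cc(OC)c2c(=O)c(O)c(-c3cccc(OCc4ccccc4)c3OCc3ccccc3)oc2c1OC | intermediate
20 | 2-[2,3-bis(benzyloxy)phenyl]-3,5,7,8-tetramethoxy-4H-chromen-4-one | COc1cc(OC)c2c(=O)c(OC)c(-c3cccc(OCc4ccccc4)c3OCc3ccccc3)oc2c1OC | intermediate
21 | boron-bound form of the target, drawn in its simplest form: 5-O-dichloroboryl, 2',3'-O-chloroboranediyl (not isolated) | COc1cc(OB(Cl)Cl)c2c(=O)c(OC)c(-c3cccc4OB(Cl)Oc34)oc2c1OC | intermediate
22 | 5,2',3'-trihydroxy-3,7,8-trimethoxyflavone, i.e. 2-(2,3-dihydroxyphenyl)-5-hydroxy-3,7,8-trimethoxy-4H-chromen-4-one | COc1cc(O)c2c(=O)c(OC)c(-c3cccc(O)c3O)oc2c1OC | target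

Total step count: 11. Longest linear sequence: 9 steps (steps 1–5, then 8–11); the alkyne branch is steps 6–7.

Steps most likely to fail

Step 8. The coupling may proceed without CO uptake (leading toward a benzofuran), the aroyl–palladium species may be captured by the amine, or oxidative addition at the hindered, electron-rich C–I bond may be slow. The fallback builds the same three bonds without palladium and sets out from 5. Compound 5 is lithiated as in step 4 and aryllithium 6 is quenched with DMF to give 3,4,6-trimethoxy-2-(methoxymethoxy)benzaldehyde F1. Addition of the lithium acetylide of 12 (n-BuLi, THF, −78 °C) gives racemic 3-[2,3-bis(benzyloxy)phenyl]-1-[3,4,6-trimethoxy-2-(methoxymethoxy)phenyl]prop-2-yn-1-ol F2. MnO2 in CH2Cl2 oxidises it to 3-[2,3-bis(benzyloxy)phenyl]-1-[3,4,6-trimethoxy-2-(methoxymethoxy)phenyl]prop-2-yn-1-one F3. HCl in MeOH removes the MOM group to give ynone 14, and diethylamine in ethanol at reflux should close it through 15. The fallback comes back to the route at 16.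

Step 9. C3 deprotonation may be incomplete, the amide base may add to the pyranone, or the boronate may protodeboronate before oxidation. The fallback sets out from 16 and oxidises the C2=C3 bond directly: dimethyldioxirane in acetone/CH2Cl2 at 0 °C should give the racemic 2,3-epoxide, 2-[2,3-bis(benzyloxy)phenyl]-2,3-epoxy-5,7,8-trimethoxychroman-4-one F4. Catalytic p-TsOH in CH2Cl2 then opens it to the 3-hydroxyflavone. The fallback comes back to the route at 19.

Step 11. The 3- or 8-methyl ether may be lost along with the 5-methyl ether, or benzyl cations may be transferred to the electron-rich rings. The fallback sets out from 20 and separates the two deprotections. Hydrogenolysis (H2, Pd/C, EtOAc/MeOH, rt) should give 2-(2,3-dihydroxyphenyl)-3,5,7,8-tetramethoxy-4H-chromen-4-one F5. Anhydrous AlCl3 in MeCN at rt, followed by dilute HCl, then cleaves only the chelated 5-methyl ether. The fallback comes back to the route at 22.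

Further compounds
F1 | step 8 | 3,4,6-trimethoxy-2-(methoxymethoxy)benzaldehyde | COc1c(OCOC)c(C=O)c(OC)cc1OC
F2 | step 8 | 3-[2,3-bis(benzyloxy)phenyl]-1-[3,4,6-trimethoxy-2-(methoxymethoxy)phenyl]prop-2-yn-1-ol (racemic) | COc1c(OCOC)c(C(O)C#Cc2cccc(OCc3ccccc3)c2OCc2ccccc2)c(OC)cc1OC
F3 | step 8 | 3-[2,3-bis(benzyloxy)phenyl]-1-[3,4,6-trimethoxy-2-(methoxymethoxy)phenyl]prop-2-yn-1-one | COc1c(OCOC)c(C(=O)C#Cc2cccc(OCc3ccccc3)c2OCc2ccccc2)c(OC)cc1OC
F4 | step 9 | 2-[2,3-bis(benzyloxy)phenyl]-2,3-epoxy-5,7,8-trimethoxychroman-4-one (racemic, cis-fused epoxide) | COc1cc(OC)c2c(c1OC)OC1(c3cccc(OCc4ccccc4)c3OCc3ccccc3)OC1C2=O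
F5 | step 11 | 2-(2,3-dihydroxyphenyl)-3,5,7,8-tetramethoxy-4H-chromen-4-one | COc1cc(OC)c2c(=O)c(OC)c(-c3cccc(O)c3O)oc2c1OC
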